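**Plan**
- Retrosynthesis: the three O–Si bonds are cut first, then the C5–C6 bond, with C6=C7 taken back to a terminal alkyne and C4–C5 to a terminal alkene. The alkyne half (fragment 1, C6–C18) is cut at C12=C13 (Wittig) and C8–C9 (propargylation); the ketone half (fragment 2, C1–C5 with ring A) is cut at C2–C3 (enolate allylation).
- Enabling feature: C6=C7 is a cis-1,2-dialkyl alkene between two plain CH2 groups (C5 and C8). C8 insulates it from the C9 carbinol, and C2–C5 insulate it from the C1 ketone on ring A (the 2,6-dihydroxy-4-methoxyphenyl ring, bought intact). It is therefore the sum of a terminal alkyne and a terminal alkene once boron has carried C5 onto C6.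
- Forward: fragment 2 in two steps; fragment 1 in six (C13–C18 phosphonium salt, C6–C12 enal, Wittig); union at C5–C6 with boron as a temporary helper put on and taken off in the same flask; global desilylation. No ring is made or broken.
- Stereochemistry: C9 (R) from a chiral-phosphoric-acid-catalysed propargylation; 10E bought with the enal; 12Z from a lithium-free Wittig reaction; 15Z bought with (Z)-hex-3-en-1-ol; 6Z from the anti 1,2-shift of the key step.

Key step: step 9

Assumption: in step 5 the (R)-configured phosphoric acid is taken to expose the Re face of the enal, as this catalyst class does with aryl and alkenyl aldehydes, which gives the (R)-carbinol; the (S)-acid would be used if the sense proved opposite.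

**Step 1**
Reactants: 1 1-(2,6-dihydroxy-4-methoxyphenyl)ethan-1-one; 2 allyl bromide (3-bromoprop-1-ene)
Product: 4 1-(2,6-dihydroxy-4-methoxyphenyl)pent-4-en-1-one, via trilithium enolate-bisphenoxide 3 (not isolated)
Conditions: LiN(i-Pr)2 (3.3 equiv), THF–DMPU, −78 → −20 °C; then 2 (1.05 equiv), −78 → 0 °C; 1 M HCl quench
Reagents that add atoms: none
Why: Alkylation of a ketone enolate within a lithium polyanion: once both chelated phenols are deprotonated, the third equivalent of base forms the C2 enolate, whose carbon is by far the most nucleophilic site, so one equivalent of the allylic bromide should be taken up by SN2 at carbon to build C2–C3.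

**Step 2**
Reactants: 4 1-(2,6-dihydroxy-4-methoxyphenyl)pent-4-en-1-one
Product: 5 1-[2,6-bis(tert-butyldimethylsilyloxy)-4-methoxyphenyl]pent-4-en-1-one
Conditions: TBSCl (2.6 equiv), imidazole, DMAP (cat.), DMF, rt → 40 °C
Reagents that add atoms: tert-butyldimethylsilyl chloride, CC(C)(C)[Si](C)(C)Cl
Why: Silyl ether formation (imidazole-promoted silylation): both phenols should be silylated while the chloride/imidazole system is too weak to form a silyl enol ether, and the two ortho silyloxy groups then shield the C1 ketone in the later steps.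

**Step 3**
Reactants: 6 (Z)-hex-3-en-1-ol
Product: 7 (Z)-1-iodohex-3-ene
Conditions: I2, PPh3, imidazole, CH2Cl2, 0 °C → rt
Reagents that add atoms: iodine, II
Why: Appel-type iodination: iodide displaces the alkoxyphosphonium ion at the primary carbon, which leaves the Z alkene untouched.

**Step 4**
Reactants: 7 (Z)-1-iodohex-3-ene
Product: 8 [(Z)-hex-3-en-1-yl]triphenylphosphonium iodide
Conditions: PPh3, MeCN, reflux
Reagents that add atoms: triphenylphosphine, c1ccc(cc1)P(c1ccccc1)c1ccccc1
Why: SN2 quaternisation of the phosphine by the primary iodide (phosphonium salt formation for the Wittig reaction).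

**Step 5**
Reactants: 9 (E)-4,4-dimethoxybut-2-enal; 10 allenylboronic acid pinacol ester [4,4,5,5-tetramethyl-2-(propa-1,2-dien-1-yl)-1,3,2-dioxaborolane]
Product: 12 (4R,2E)-1,1-dimethoxyhept-2-en-6-yn-4-ol, via pinacol borate ester of the carbinol 11 (not isolated)
Conditions: 10 (1.5 equiv), (R)-3,3'-bis(2,4,6-triisopropylphenyl)-1,1'-binaphthyl-2,2'-diyl hydrogen phosphate (10 mol %), 4 Å MS, toluene, 0 °C; then aq. NaHCO3
Reagents that add atoms: none
Why: Chiral Brønsted-acid-catalysed propargylation of an aldehyde with an allenylboronate (SE2' allenylboration through a closed six-membered transition state): the phosphate bridges a boronate oxygen and the formyl hydrogen and is expected to expose the Re face, which sets C9 as R, while the terminal alkyne comes out directly and the 10E alkene is carried in unchanged.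

**Step 6**
Reactants: 12 (4R,2E)-1,1-dimethoxyhept-2-en-6-yn-4-ol
Product: 13 (4R,2E)-4-(tert-butyldimethylsilyloxy)-1,1-dimethoxyhept-2-en-6-yne
Conditions: TBSCl, imidazole, DMF, 0 °C → rt
Reagents that add atoms: tert-butyldimethylsilyl chloride, CC(C)(C)[Si](C)(C)Cl
Why: Silyl ether formation on the secondary allylic alcohol under buffered conditions that leave the acetal intact.

**Step 7**
Reactants: 13 (4R,2E)-4-(tert-butyldimethylsilyloxy)-1,1-dimethoxyhept-2-en-6-yne
Product: 14 (4R,2E)-4-(tert-butyldimethylsilyloxy)hept-2-en-6-ynal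
Conditions: p-TsOH·H2O (5 mol %), acetone–H2O (10:1), 0 °C
Reagents that add atoms: water, O
Why: Acid-catalysed hydrolysis of an α,β-unsaturated acetal: the allylic oxocarbenium ion forms easily, so catalytic acid at 0 °C should free the enal without loss of the secondary silyl ether or of the E geometry, which is the stable one.

**Step 8**
Reactants: 8 [(Z)-hex-3-en-1-yl]triphenylphosphonium iodide; 14 (4R,2E)-4-(tert-butyldimethylsilyloxy)hept-2-en-6-ynal
Product: 16 (4R,5E,7Z,10Z)-4-(tert-butyldimethylsilyloxy)trideca-5,7,10-trien-1-yne, via hexenylidene ylide 15 (not isolated)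
Conditions: 8 (1.3 equiv), NaN(SiMe3)2 (1.25 equiv), THF, −78 → 0 °C; then 14, THF–DMPU, −78 → −20 °C
Reagents that add atoms: none
Why: Wittig olefination with a non-stabilised ylide under lithium-free conditions: kinetic formation of the cis-oxaphosphetane should give the 12Z alkene, the ylide is not basic enough to remove the acetylenic hydrogen, and C9 is not touched.

**Step 9**
Reactants: 5 1-[2,6-bis(tert-butyldimethylsilyloxy)-4-methoxyphenyl]pent-4-en-1-one; 16 (4R,5E,7Z,10Z)-4-(tert-butyldimethylsilyloxy)trideca-5,7,10-trien-1-yne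
Product: 19 (9R,6Z,10E,12Z,15Z)-1-[2,6-bis(tert-butyldimethylsilyloxy)-4-methoxyphenyl]-9-(tert-butyldimethylsilyloxy)octadeca-6,10,12,15-tetraen-1-one, via B-alkyl-9-BBN 17 (not isolated), via B-alkenyl-9-BBN 18 (not isolated)
Conditions: 5 (1.5 equiv), 9-borabicyclo[3.3.1]nonane (9-BBN-H, 1.5 equiv of B–H), THF, 0 °C → rt; then 16 (1.0 equiv), chloro[1,3-bis(2,6-diisopropylphenyl)imidazol-2-ylidene]silver [(IPr)AgCl, 5 mol %], KOMe (10 mol %), MeOH (3 equiv), 1,4-dioxane, 45 °C
Reagents that add atoms: none
Why: Hydroboration of the terminal alkene of 5 should give the primary alkylborane 17 (anti-Markovnikov; the alkene outruns the C1 ketone, which is twisted out of conjugation and shielded by two ortho silyloxy groups); the silver acetylide formed at C6–H of 16 is then expected to bind 17 as an alkynylborate, in which the primary alkyl group (C5) migrates from boron to C6 while silver takes up C7 on the opposite face, and methanol finally replaces the C7–Ag bond and the C6–B bond of 18 by C–H with retention. The closest known reaction type is the silver-catalysed hydroalkylation of terminal alkynes with B-alkyl-9-BBN reagents made from terminal alkenes, an electrophile-induced 1,2-metallate (boronate) rearrangement. No ring is closed and no stereocentre is created; the new stereo-element is the C6=C7 geometry, fixed as Z because the migrating C5 and the electrophile at C7 must enter anti, which leaves C5 and C8 cis after two retentive protonolyses. The C9 centre, the 10E,12Z-diene and the 15Z alkene should stay untouched, since no B–H is left once 17 is formed and only a terminal C–H can enter the silver cycle. The step needs site selectivity (the terminal alkyne over three internal alkenes, primary alkyl migration over the bicyclic B–C bonds) and survival of the aryl silyl ethers: the first is secured by the single acetylenic C–H of 16 and the unhindered primary C5–B bond, the second by using only catalytic methoxide, which is held as a borate by the excess of 17.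

**Step 10**
Reactants: 19 (9R,6Z,10E,12Z,15Z)-1-[2,6-bis(tert-butyldimethylsilyloxy)-4-methoxyphenyl]-9-(tert-butyldimethylsilyloxy)octadeca-6,10,12,15-tetraen-1-one
Product: 20 (9R,6Z,10E,12Z,15Z)-1-(2,6-dihydroxy-4-methoxyphenyl)-9-hydroxyoctadeca-6,10,12,15-tetraen-1-one
Conditions: Bu4NF (5 equiv), AcOH (5 equiv), THF, 0 °C → rt
Reagents that add atoms: none
Why: Fluoride-induced desilylation: formation of the strong Si–F bond should cleave the two aryl silyl ethers at once and the secondary allylic one more slowly, with the acetic acid buffer keeping the medium near neutral for the dienyl carbinol and the acylphloroglucinol.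

**Compound list**
1 | 1-(2,6-dihydroxy-4-methoxyphenyl)ethan-1-one | CC(=O)c1c(O)cc(OC)cc1O | starting material
2 | allyl bromide (3-bromoprop-1-ene) | C=CCBr | starting material
3 | trilithium enolate-bisphenoxide of 1 (formed in the flask) | [Li+].[Li+].[Li+].C=C([O-])c1c([O-])cc(OC)cc1[O-] | intermediate
4 | 1-(2,6-dihydroxy-4-methoxyphenyl)pent-4-en-1-one | C=CCCC(=O)c1c(O)cc(OC)cc1O | intermediate
5 | 1-[2,6-bis(tert-butyldimethylsilyloxy)-4-methoxyphenyl]pent-4-en-1-one | C=CCCC(=O)c1c(O[Si](C)(C)C(C)(C)C)cc(OC)cc1O[Si](C)(C)C(C)(C)C | intermediate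
6 | (Z)-hex-3-en-1-ol | CC/C=C\CCO | starting material
7 | (Z)-1-iodohex-3-ene | CC/C=C\CCI | intermediate
8 | [(Z)-hex-3-en-1-yl]triphenylphosphonium iodide | CC/C=C\CC[P+](c1ccccc1)(c1ccccc1)c1ccccc1.[I-] | intermediate
9 | (E)-4,4-dimethoxybut-2-enal | COC(OC)/C=C/C=O | starting material
10 | allenylboronic acid pinacol ester | C=C=CB1OC(C)(C)C(C)(C)O1 | starting material
11 | 2-{[(4R,2E)-1,1-dimethoxyhept-2-en-6-yn-4-yl]oxy}-4,4,5,5-tetramethyl-1,3,2-dioxaborolane (formed in the flask) | COC(OC)/C=C/[C@H](OB1OC(C)(C)C(C)(C)O1)CC#C | intermediate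
12 | (4R,2E)-1,1-dimethoxyhept-2-en-6-yn-4-ol | COC(OC)/C=C/[C@H](O)CC#C | intermediate
13 | (4R,2E)-4-(tert-butyldimethylsilyloxy)-1,1-dimethoxyhept-2-en-6-yne | COC(OC)/C=C/[C@H](O[Si](C)(C)C(C)(C)C)CC#C | intermediate
14 | (4R,2E)-4-(tert-butyldimethylsilyloxy)hept-2-en-6-ynal | O=C/C=C/[C@H](O[Si](C)(C)C(C)(C)C)CC#C | intermediate
15 | [(Z)-hex-3-en-1-ylidene]triphenylphosphorane (formed in the flask) | CC/C=C\CC=P(c1ccccc1)(c1ccccc1)c1ccccc1 | intermediate
16 | (4R,5E,7Z,10Z)-4-(tert-butyldimethylsilyloxy)trideca-5,7,10-trien-1-yne | CC/C=C\C/C=C\C=C\[C@H](O[Si](C)(C)C(C)(C)C)CC#C | intermediate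
17 | 9-{5-[2,6-bis(tert-butyldimethylsilyloxy)-4-methoxyphenyl]-5-oxopentyl}-9-borabicyclo[3.3.1]nonane (formed in the flask) | O=C(CCCCB1C2CCCC1CCC2)c1c(O[Si](C)(C)C(C)(C)C)cc(OC)cc1O[Si](C)(C)C(C)(C)C | intermediate
18 | 9-[(9R,6Z,10E,12Z,15Z)-1-[2,6-bis(tert-butyldimethylsilyloxy)-4-methoxyphenyl]-9-(tert-butyldimethylsilyloxy)-1-oxooctadeca-6,10,12,15-tetraen-6-yl]-9-borabicyclo[3.3.1]nonane, C5 cis to C8 (formed in the flask) | CC/C=C\C/C=C\C=C\[C@H](O[Si](C)(C)C(C)(C)C)C/C=C(\CCCCC(=O)c1c(O[Si](C)(C)C(C)(C)C)cc(OC)cc1O[Si](C)(C)C(C)(C)C)B1C2CCCC1CCC2 | intermediate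
19 | (9R,6Z,10E,12Z,15Z)-1-[2,6-bis(tert-butyldimethylsilyloxy)-4-methoxyphenyl]-9-(tert-butyldimethylsilyloxy)octadeca-6,10,12,15-tetraen-1-one | CC/C=C\C/C=C\C=C\[C@H](O[Si](C)(C)C(C)(C)C)C/C=C\CCCCC(=O)c1c(O[Si](C)(C)C(C)(C)C)cc(OC)cc1O[Si](C)(C)C(C)(C)C | intermediate
20 | (9R,6Z,10E,12Z,15Z)-1-(2,6-dihydroxy-4-methoxyphenyl)-9-hydroxyoctadeca-6,10,12,15-tetraen-1-one | CC/C=C\C/C=C\C=C\[C@H](O)C/C=C\CCCCC(=O)c1c(O)cc(OC)cc1O | target

**Totals**
Total step count: 10. Longest linear sequence: 6 steps (steps 5, 6, 7, 8, 9, 10).

**Steps most likely to fail**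

1. Step 9. The process at risk is the 1,2-shift itself: a ring B–C bond of the bicyclic boron unit may migrate in place of the primary alkyl group, or the protodeboronation of the alkenylborane may stall, and either would erode yield or Z purity. The fallback replaces the metallate shift by a halide-based cross-coupling; it sets out from 16 and comes back at 19. 16 would be iodinated at the acetylenic carbon (N-iodosuccinimide, AgNO3 cat., acetone) to (4R,5E,7Z,10Z)-4-(tert-butyldimethylsilyloxy)-1-iodotrideca-5,7,10-trien-1-yne F1. Cis-reduction of the iodoalkyne with diimide (2-nitrobenzenesulfonyl hydrazide, Et3N, THF–i-PrOH) should give (1Z,4R,5E,7Z,10Z)-4-(tert-butyldimethylsilyloxy)-1-iodotrideca-1,5,7,10-tetraene F2. B-alkyl Suzuki–Miyaura coupling of F2 with 17 ([1,1'-bis(diphenylphosphino)ferrocene]PdCl2, AsPh3, aq. K3PO4, THF–DMF, rt) should then give 19 with retention of the Z geometry. Any loss of aryl silyl groups to the base would not matter, since step 10 removes them.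

2. Step 1. The process at risk is the alkylation of the aggregated polyanion: O-allylation of the phenoxides, double alkylation at C2 or incomplete enolisation. The fallback works on a protected mono-enolate; it sets out from 1 and comes back at 4. 1 would be converted (chloromethyl methyl ether, NaH, DMF) into 1-[4-methoxy-2,6-bis(methoxymethoxy)phenyl]ethan-1-one F3. Its lithium enolate (LiN(i-Pr)2, THF, −78 °C) would be allylated with 2 to 1-[4-methoxy-2,6-bis(methoxymethoxy)phenyl]pent-4-en-1-one F4, and methanolic HCl (40 °C) should release 4.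

3. Step 5. The process at risk is catalyst control: insufficient facial discrimination on a slim linear enal, or acid-induced ionisation of the dimethyl acetal. The fallback replaces asymmetric catalysis by resolution; it sets out from 9 and comes back at 12. Barbier propargylation of 9 (propargyl bromide, Zn, THF–aq. NH4Cl, 0 °C) would give racemic (2E)-1,1-dimethoxyhept-2-en-6-yn-4-ol F5. Lipase-mediated acylation (immobilised Candida antarctica lipase B, vinyl acetate, MTBE) is expected, by the empirical size rule for secondary alcohols (larger alkenyl arm against the slim propargyl arm), to acylate the R enantiomer to (4R,2E)-1,1-dimethoxyhept-2-en-6-yn-4-yl acetate F6. F6 would be separated from the unreacted S alcohol and cleaved with K2CO3 in MeOH to 12.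

**Further compounds**
F1 | step 9 | (4R,5E,7Z,10Z)-4-(tert-butyldimethylsilyloxy)-1-iodotrideca-5,7,10-trien-1-yne | CC/C=C\C/C=C\C=C\[C@H](O[Si](C)(C)C(C)(C)C)CC#CI
F2 | step 9 | (1Z,4R,5E,7Z,10Z)-4-(tert-butyldimethylsilyloxy)-1-iodotrideca-1,5,7,10-tetraene | CC/C=C\C/C=C\C=C\[C@H](O[Si](C)(C)C(C)(C)C)C/C=C\I
F3 | step 1 | 1-[4-methoxy-2,6-bis(methoxymethoxy)phenyl]ethan-1-one | CC(=O)c1c(OCOC)cc(OC)cc1OCOC
F4 | step 1 | 1-[4-methoxy-2,6-bis(methoxymethoxy)phenyl]pent-4-en-1-one | C=CCCC(=O)c1c(OCOC)cc(OC)cc1OCOC
F5 | step 5 | racemic (2E)-1,1-dimethoxyhept-2-en-6-yn-4-ol | COC(OC)/C=C/C(O)CC#C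
F6 | step 5 | (4R,2E)-1,1-dimethoxyhept-2-en-6-yn-4-yl acetate | COC(OC)/C=C/[C@H](OC(C)=O)CC#C
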